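The numbers in the tables come from a simulation from invented constants.

The links of the alpha run fade at 0.296 /min, read from first to last reading, and extrapolated back to its start that puts about 37.9% of its first end groups into links. Yet first end groups read 0.4% at 1.33 min, so a second product took the remainder.

| flask | first end groups | second end groups | remark | time |
|---|---|---|---|---|
| beta | 0.15 M | 0.74 equiv | run made earlier |  |
| alpha | 0.15 M | 2.2 equiv | run made earlier |  |
| Monday's | 0.15 M | 1.10 equiv |  | 6.0 min |
| Saturday's | 0.25 M | 1.10 equiv |  | 6.0 min |
| Tuesday's | 0.40 M | 1.10 equiv |  | 6.0 min |
| Friday's | 0.60 M | 1.10 equiv |  | 6.0 min |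
| Sunday's | 0.80 M | 1.10 equiv |  | 6.0 min |

| run | time / min | links / % | first end groups / % |
|---|---|---|---|
| beta | 0.250 | 8.4 | 25.2 |
| beta | 0.500 | 7.4 | 26.3 |
| beta | 0.833 | 6.7 | 26.1 |
| beta | 1.33 | 3.8 | 25.8 |
| beta | 2.00 | 3.3 | 25.9 |
| beta | 4.00 | 2.4 | 26.5 |
| alpha | 0.667 | 31.1 | 1.7 |
| alpha | 1.33 | 26.4 | 0.4 |
| alpha | 2.00 | 22.7 | 0.4 |
| alpha | 2.50 | 18.5 | 0.3 |
| alpha | 3.00 | 16.6 | 1.2 |
| alpha | 4.00 | 11.6 | 2.0 |

(scatter of a reading: 0.5 percentage points)

- the numbers in the tables scatter by 0.5 percentage points (one standard deviation)
- "hardly changes" means that all values lie within two and a half points (for a concentration: within two and a half percent of the largest)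

- [links] at the end for Monday's, Saturday's, Tuesday's, Friday's, Sunday's, in this order
- the shape of the row from first to last (hardly changes / rises, then falls / falls all the way / rises all the way / falls, then rises)

Take the main step first. First end groups and second end groups go one for one, as the beta run shows by levelling near 26.5% first end groups after a charge of 0.74 equiv. With links as sole product and first end groups as limiting reagent, the count is 0.15 M of links for Monday's and 0.80 M for Sunday's.

Now add the second product and compare rates at one moment. We assume that link formation scales with [second end groups] and the other route does not. The link share is then [second end groups]/([second end groups] + c). The mean [second end groups] in the alpha run is 0.255 M, so c is 0.418 M. We call c the crossover concentration, the [second end groups] at which both routes run equally fast; it is a selectivity written as a concentration. That c stays fixed between flasks is our assumption: both earlier runs start at 0.15 M of first end groups.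

Then add the fade. We take it as links coming apart, with the freed pair re-forming links at that same share. The alpha run kept 0.180 M of second end groups, so the bare coming-apart constant is 0.423 /min. Monday's keeps 0.0150 M and Sunday's 0.0800 M, so both should fade faster than the alpha run.

| Flask | Mean [second end groups] | Link share | Fade | [links] at the end |
|---|---|---|---|---|
| Monday's | 0.0900 M | 17.7% | 0.409 /min | 0.00229 M |
| Sunday's | 0.480 M | 53.4% | 0.355 /min | 0.0507 M |

The forecast gives 0.0042 M, 0.009 M, 0.018 M, 0.032 M and 0.048 M, a row that rises all the way, on the ground that “the final links rise with charge”. Our reckoning is lower on Monday's and higher on Sunday's.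

The flasks give 0.00246 M, 0.00640 M, 0.0152 M, 0.0319 M and 0.0539 M; the row rises all the way.

    first end groups + second end groups ⇌ links (K = 42.0 /M, k = 0.290 /M/s)
    first end groups + second end groups → rings, rate k2*[first end groups] as long as [second end groups] is above zero (k = 0.120 /s)

Sunday's ends at 0.0539 M of links, while the same flask without rings ends at 0.704 M and without the way back at 0.401 M, so the step to rings and the way back together hold links down. At 6.00 min, Sunday's holds 0.0827 M of second end groups, so with c at 0.418 M the forward step to rings runs 5.05 times as fast as the forward step to links. Monday's holds 0.0151 M at that time, which gives 27.7 times, and its links fall from 5.42% at 3.00 min to 1.64% at 6.00 min.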